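Readings and results come from a simulation from invented constants; scatter was added.

- The pitfall is to read lost starting material as target: by 8.00 h the oak run has lost 24.0% of its starting material but shows 13.6% target.

| flask | starting material | reagent in the second phase | remark | time | volume of the second phase over the first |
|---|---|---|---|---|---|
| oak | 2 M | 1.05 equiv | run made earlier |  |  |
| flask | 1.0 M | 1.05 equiv |  | 25 h | 1.0 |

oak run (percent of the starting material charged)

| time / h | target / % | starting material / % |
|---|---|---|
| 2.00 | 3.9 | 95.5 |
| 4.00 | 9.2 | 87.1 |
| 6.00 | 12.2 | 80.8 |
| 8.00 | 13.6 | 76.0 |

(each reading ± 1 percentage point)

- in the second phase: reagent in the second phase; everything else is in the first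
- charges count per volume of the first phase; a concentration in a rate is the amount of a species over the volume of its own phase; every rate counts per litre of the first phase
- steps thought possible: reagent in the reaction phase -> decomposed reagent; starting material -> decomposition product; target <-> isomer of the product; reagent in the reaction phase <-> reagent in the second phase; starting material + reagent in the reaction phase -> target
- the earlier runs hold the two phases in the same ratio of volumes as the flask asked about

- target at 25 h, in percent of the starting material charged
- the change that raises the amount of target at 25 h, in percent of the starting material charged most ("none" if none brings more than 2 percentage points) (Tuesday's / Saturday's / none)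
- amount of target at 25 h, in percent of the starting material charged, after Tuesday's

- Fastest rung: I define q as the starting material gone but not found as target, over the target present. In the oak run it climbs from 0.154 at 2.00 h to 0.765 at 8.00 h. I take q as a clock of a first-order loss of target, independent of the charge.
- Slower rung: the oak run's specific loss of starting material falls from 0.0460 /h to 0.0306 /h. I read that as a decay of 0.102 /h, so the reagent's push has a half-life, as read, of 6.80 h, shorter than the 25 h asked.
- Last rung: I treat the loss as pseudo-first-order with a fading rate. Its exposure L, minus the logarithm of the fraction left, reaches 0.498 for the oak run at 25 h.
- My reckoning: the flask has half the reagent per litre, so I scale L by that ratio, and 22.0% of the starting material reacts. Holding q at 0.765 gives 12.5% target. For Saturday's I take the oak run's L, which gives 22.2%, while I expect Tuesday's to stay near 12.5%.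
- The forecast says 6.5% (3.5% to 11%), Saturday's and 5% after Tuesday's, since "By 25 h much target has isomerised".

    reagent in the reaction phase → decomposed reagent (k = 0.430 /h)
    starting material → decomposition product (k = 4.00 × 10⁻⁴ /h)
    target ⇌ isomer of the product (K = 1.10, k = 0.300 /h)
    reagent in the reaction phase ⇌ reagent in the second phase, rate k4*([reagent in the reaction phase] - [reagent in the second phase]/K4) per volume of the first phase (partition coefficient = 2.40, kL = 0.310 /h)
    starting material + reagent in the reaction phase → target (k = 0.200 /M/h)

- The flask gives 12.6%, 13.5% after Tuesday's, and Saturday's as the best change, worth 9.8 percentage points. The relaxation half-life of target and isomer of the product, both ways together, 1.21 h, is short against 25 h. Here q stands at 1.11, above my 0.765, and 26.5% reacted, above my 22.0%, so my close number rests on two misses that cancel.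
- The neighbouring flask is this flask stopped at 6.0 h. Half the oak run's L at that time gives 10.1% reacted, and the same clock gives q of 0.574, below 0.765, so I expect 6.42% target. It holds 6.69% target.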